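Ring A is the mono-hydroxy ring; ring B is numbered b1 (C–OAr), b2 (C–OH), b3, b4 (C–OH), b5, b6 (C–chain). Ring B is a 5-alkylresorcinol, and its crowded ether carbon b1, flanked by b2 and b6, corresponds to the central carbon of a malonate in a Michael–Claisen resorcinol annulation with an alk-3-en-2-one. Disconnecting b1–b6 and b2–b3 therefore opens the 20-membered ring and ring B together. In one base-mediated operation the key step re-forms both bonds, macrocycle by Michael addition, ring B by Claisen condensation. Its precursor is a ring A dimethyl aryloxymalonate, made by plain O-alkylation of an unhindered phenol, whose fourteen-methylene chain ends in an (E)-methyl enone.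

Key step: step 6

Assumption: in step 8 methanol is taken to condense at the unhindered b4 carbonyl, so that ring B emerges as its b4 methyl ether 18; a b2 methyl or a dimethyl ether formed alongside would be cleaved by BBr3 in step 9 in the same way.

Step 1
Reactants: 1 3,5-dimethoxybenzyl chloride; 2 1,12-dibromododecane
Product: 4 1-(13-bromotridecyl)-3,5-dimethoxybenzene, via 3,5-dimethoxybenzylmagnesium chloride 3 (not isolated)
Conditions: Mg, THF, 0 to 20 °C; then 2 (3 equiv), Li2CuCl4 (3 mol%), THF, −10 to 20 °C
Reagents that add atoms: none
Why: Copper-catalysed cross-coupling of a benzylic Grignard reagent with a primary alkyl bromide is a dependable sp3–sp3 bond formation, and the threefold excess of the symmetrical dibromide (recoverable) should keep double coupling minor.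

Step 2
Reactants: 4 1-(13-bromotridecyl)-3,5-dimethoxybenzene; 5 allylmagnesium bromide
Product: 6 1-(hexadec-15-en-1-yl)-3,5-dimethoxybenzene
Conditions: 5 (2 equiv), Li2CuCl4 (3 mol%), THF, 0 to 20 °C
Reagents that add atoms: none
Why: Copper-catalysed Grignard alkylation of the primary bromide by the allyl reagent should extend the chain by three carbons and install the terminal alkene in one operation.

Step 3
Reactants: 6 1-(hexadec-15-en-1-yl)-3,5-dimethoxybenzene
Product: 7 3-(hexadec-15-en-1-yl)-5-methoxyphenol
Conditions: NaSEt (4 equiv), DMF, 140 °C; then HCl (aq)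
Reagents that add atoms: none
Why: Thiolate SN2 demethylation of an aryl methyl ether should stop after one cleavage because the phenoxide formed is too poor a leaving group for a second one, and the isolated alkene is inert to the thiolate.

Step 4
Reactants: 7 3-(hexadec-15-en-1-yl)-5-methoxyphenol; 8 dimethyl chloromalonate
Product: 9 dimethyl 2-[3-(hexadec-15-en-1-yl)-5-methoxyphenoxy]malonate
Conditions: 8 (1.2 equiv), K2CO3 (2 equiv), acetone, 56 °C
Reagents that add atoms: none
Why: In this Williamson-type O-alkylation the unhindered phenoxide displaces chloride from the doubly activated alpha-chloro diester, so the oxygen destined for crowded b1 is attached before ring B exists.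

Step 5
Reactants: 9 dimethyl 2-[3-(hexadec-15-en-1-yl)-5-methoxyphenoxy]malonate; 10 methyl vinyl ketone
Product: 11 dimethyl 2-{3-methoxy-5-[(15E)-17-oxooctadec-15-en-1-yl]phenoxy}malonate
Conditions: 10 (5 equiv), second-generation Grubbs catalyst (5 mol%), CH2Cl2, 40 °C
Reagents that add atoms: none
Why: Olefin cross-metathesis of an unhindered terminal alkene with an electron-poor vinyl ketone should favour the cross product as the E isomer, and its neutral conditions leave the acidic malonate C–H alone, so donor and acceptor first meet base in step 6.

Step 6
Reactants: 11 dimethyl 2-{3-methoxy-5-[(15E)-17-oxooctadec-15-en-1-yl]phenoxy}malonate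
Product: 13 macrocyclic methyl 1-aryloxy-2,4-dioxocyclohexane-1-carboxylate (ring B: b1 quaternary C bearing O–ring A and CO2Me; b2 and b4 C=O; b6 CH joined to ring A by (CH2)14; diastereomer mixture), via macrocyclic Michael adduct 12 (not isolated)
Conditions: NaOMe (3 equiv), MeOH–THF, 65 °C, 11 added slowly to a final concentration of about 1 mM; then HCl (aq), 0 °C
Reagents that add atoms: none
Why: Proposed new method: methoxide ionises the malonate C–H and the resulting carbanion attacks the enone beta-carbon (chain C15, the future b6) in a reversible conjugate addition (b1–b6, 20-exo-trig macrocyclisation); the ketone enolate so formed equilibrates to its methyl terminus, which acylates either of the two diastereotopic ester groups (b2–b3, 6-exo-trig Claisen closure of ring B) with loss of methoxide. The nearest established reaction type is the intermolecular Michael–Claisen condensation of dialkyl malonates with alk-3-en-2-ones that furnishes 5-alkylcyclohexane-1,3-diones; what is untested is the Michael step at macrocyclic distance with a fully substituted, oxygen-bearing donor carbon. Stereocentres b1 and b6 arise without control by any element of the substrate, which is acceptable because both are flattened on aromatisation. Two selectivities are required: cyclisation over oligomerisation, secured by slow addition to about 1 mM and by the Michael step staying reversible until the Claisen step traps the cyclic adduct, and bond formation at the right atoms, secured because the malonate carbon is the only carbon acid acidic enough to add and because only the ketone methyl can reach an ester through a six-membered transition state (the alpha-methylene b5 would close a cyclobutanone). The acidic 1,3-dione is deprotonated as it forms, which should render the cascade irreversible overall.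

Step 7
Reactants: 13 macrocyclic methyl 1-aryloxy-2,4-dioxocyclohexane-1-carboxylate
Product: 15 macrocyclic 4-aryloxy-5-alkylcyclohexane-1,3-dione (b1 now CH–O–ring A; diastereomer mixture), via beta-keto acid 14 (not isolated)
Conditions: NaOH (aq), MeOH–THF, 65 °C; then HCl (aq) to pH 1, 65 °C
Reagents that add atoms: none
Why: Saponification followed by acidification should give a beta-keto acid that loses CO2 through the usual six-membered transition state, while under base the dione is masked as its enolate, which protects ring B from retro-Claisen cleavage.

Step 8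
Reactants: 15 macrocyclic 4-aryloxy-5-alkylcyclohexane-1,3-dione
Product: 18 macrocyclic diaryl ether with ring A OMe and ring B b2-OH b4-OMe, via vinylogous methyl ester 16 (not isolated), via b1-iodo ketone 17 (not isolated)
Conditions: I2 (2.2 equiv), MeOH, 65 °C
Reagents that add atoms: methanol, CO
Why: In this iodine–methanol aromatisation of a cyclohexane-1,3-dione, acid-catalysed enol ether formation at b4, iodination at b1 (alpha to the b2 carbonyl), loss of HI toward b6 and tautomerisation should give the phenol, while the HI formed keeps the electron-rich arenes from being iodinated.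

Step 9
Reactants: 18 macrocyclic diaryl ether with ring A OMe and ring B b2-OH b4-OMe
Product: 19 target macrocycle CNP0173380.0
Conditions: BBr3 (6 equiv), CH2Cl2, −78 to 20 °C; then H2O
Reagents that add atoms: none
Why: Lewis acid-mediated aryl methyl ether cleavage by BBr3 should remove both methyl groups by bromide attack at CH3, while the diaryl ether, which has no sp3 C–O bond, is inert.

Compound list
1 | 3,5-dimethoxybenzyl chloride | COc1cc(CCl)cc(OC)c1 | starting material
2 | 1,12-dibromododecane | BrCCCCCCCCCCCCBr | starting material
3 | 3,5-dimethoxybenzylmagnesium chloride (formed in situ) | COc1cc(C[Mg]Cl)cc(OC)c1 | intermediate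
4 | 1-(13-bromotridecyl)-3,5-dimethoxybenzene | COc1cc(CCCCCCCCCCCCCBr)cc(OC)c1 | intermediate
5 | allylmagnesium bromide | C=CC[Mg]Br | starting material
6 | 1-(hexadec-15-en-1-yl)-3,5-dimethoxybenzene | COc1cc(CCCCCCCCCCCCCCC=C)cc(OC)c1 | intermediate
7 | 3-(hexadec-15-en-1-yl)-5-methoxyphenol | COc1cc(O)cc(CCCCCCCCCCCCCCC=C)c1 | intermediate
8 | dimethyl chloromalonate | COC(=O)C(Cl)C(=O)OC | starting material
9 | dimethyl 2-[3-(hexadec-15-en-1-yl)-5-methoxyphenoxy]malonate | COc1cc(OC(C(=O)OC)C(=O)OC)cc(c1)CCCCCCCCCCCCCCC=C | intermediate
10 | methyl vinyl ketone (but-3-en-2-one) | CC(=O)C=C | starting material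
11 | dimethyl 2-{3-methoxy-5-[(15E)-17-oxooctadec-15-en-1-yl]phenoxy}malonate, key-step precursor | COc1cc(OC(C(=O)OC)C(=O)OC)cc(c1)CCCCCCCCCCCCCC/C=C/C(C)=O | intermediate
12 | macrocyclic Michael adduct (formed in situ): dimethyl malonate whose central carbon b1 carries the ring A oxygen and is bonded to b6; b6 carries the (CH2)14 chain to ring A and a 2-oxopropyl group; 20-membered ring; racemate | COC(=O)C1(C(=O)OC)Oc2cc(OC)cc(c2)CCCCCCCCCCCCCCC1CC(C)=O | intermediate
13 | key-step product: macrocyclic methyl 1-aryloxy-2,4-dioxocyclohexane-1-carboxylate; cyclohexane C1 (b1) bears CO2Me and the ring A oxygen, C2 (b2) and C4 (b4) are ketones, C6 (b6) is tied to ring A by (CH2)14; diastereomer mixture at b1 and b6 | COC(=O)C12Oc3cc(OC)cc(c3)CCCCCCCCCCCCCCC1CC(=O)CC2=O | intermediate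
14 | carboxylic acid corresponding to 13 (formed in situ) | OC(=O)C12Oc3cc(OC)cc(c3)CCCCCCCCCCCCCCC1CC(=O)CC2=O | intermediate
15 | macrocyclic 4-aryloxy-5-alkylcyclohexane-1,3-dione; b1 is CH–O–ring A, b6 is CH–chain; diastereomer mixture | O=C1CC(=O)C2Oc3cc(OC)cc(c3)CCCCCCCCCCCCCCC2C1 | intermediate
16 | vinylogous methyl ester of 15: 3-methoxycyclohex-2-enone with OMe on b4, C=C b3=b4 and C=O on b2 (formed in situ) | COC1=CC(=O)C2Oc3cc(OC)cc(c3)CCCCCCCCCCCCCCC2C1 | intermediate
17 | b1-iodo derivative of 16 (formed in situ) | COC1=CC(=O)C2(I)Oc3cc(OC)cc(c3)CCCCCCCCCCCCCCC2C1 | intermediate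
18 | macrocyclic diaryl ether, ring A OMe, ring B b2-OH and b4-OMe (achiral) | COc1cc2cc(c1)Oc1c(O)cc(OC)cc1CCCCCCCCCCCCCC2 | intermediate
19 | CNP0173380.0: macrocyclic diaryl ether, ring A 3-hydroxy, ring B 2,4-dihydroxy, (CH2)14 bridge; achiral, no stereocentre | Oc1cc2cc(c1)Oc1c(O)cc(O)cc1CCCCCCCCCCCCCC2 | target

Total step count: 9. Longest linear sequence: 9 steps (1 to 19).

Steps most likely to fail

Step 6. Intermolecular conjugate addition may outrun ring closure and give oligomers. The Michael equilibrium of the fully substituted donor may also lie so far on the open side that methoxide addition and aldol self-condensation consume the enone before the Claisen step can trap the ring. The fallback uses known chemistry only: ring B is brought in preformed and the macrocycle is closed by olefin metathesis. It sets out from Grignard reagent 3 and allyl reagent 5 and returns at 19. Li2CuCl4-catalysed coupling of 3 with excess 1,10-dibromodecane gives 1-(11-bromoundecyl)-3,5-dimethoxybenzene F1. Allylation with 5 gives 1,3-dimethoxy-5-(tetradec-13-en-1-yl)benzene F2, and NaSEt in DMF gives 3-methoxy-5-(tetradec-13-en-1-yl)phenol F3. Ullmann ether coupling with commercial 2-bromo-3,5-dimethoxybenzaldehyde (CuI, picolinic acid, K3PO4, DMSO, 90 °C), assisted by the ortho formyl group, gives 3,5-dimethoxy-2-[3-methoxy-5-(tetradec-13-en-1-yl)phenoxy]benzaldehyde F4. Wittig methylenation (Ph3P=CH2, THF) gives the styrene 1-ethenyl-3,5-dimethoxy-2-[3-methoxy-5-(tetradec-13-en-1-yl)phenoxy]benzene F5. Ring-closing metathesis (second-generation Grubbs catalyst, CH2Cl2, 40 °C, about 1 mM) gives the 20-membered macrocyclic styrenyl alkene F6 (E/Z mixture). Hydrogenation (H2, Pd/C, EtOAc) gives the tri-O-methyl ether of the target F7, and BBr3 then cleaves all three methyl ethers to give 19.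

Step 8. Acid-promoted ionisation of the aryloxy group at b1 would expel the ring A phenol and open the macrocycle, and reduction of the intermediate iodide by HI may compete with loss of HI, so that aromatisation stalls. The fallback replaces halogenation by selenoxide elimination; it sets out from 15 and returns at 18. Vinylogous ester 16 is prepared deliberately from 15 (MeOH, HC(OMe)3, TsOH cat.) and isolated. Kinetic deprotonation at b1 with LiN(iPr)2 (THF, −78 °C) and trapping with PhSeCl gives the b1 phenylselenide of 16 F8. H2O2 (CH2Cl2, 0 to 20 °C) oxidises selenium; syn-elimination toward the b6 hydrogen and tautomerisation then give 18.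

Step 7. Hydroxide may attack the hindered, enolate-shielded ester too slowly, and forcing conditions may then open ring B by retro-Claisen cleavage. The fallback is a Krapcho dealkoxycarbonylation from 13 to 15: LiCl in wet DMSO at 140 °C removes the ester methyl by SN2 attack of chloride, and the carboxylate loses CO2 directly to the dione enolate with no hydroxide present. This detour makes no compound outside the list (F0).

Further compounds
F1 | step 6 | 1-(11-bromoundecyl)-3,5-dimethoxybenzene | COc1cc(CCCCCCCCCCCBr)cc(OC)c1
F2 | step 6 | 1,3-dimethoxy-5-(tetradec-13-en-1-yl)benzene | COc1cc(CCCCCCCCCCCCC=C)cc(OC)c1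
F3 | step 6 | 3-methoxy-5-(tetradec-13-en-1-yl)phenol | COc1cc(O)cc(CCCCCCCCCCCCC=C)c1
F4 | step 6 | 3,5-dimethoxy-2-[3-methoxy-5-(tetradec-13-en-1-yl)phenoxy]benzaldehyde | COc1cc(C=O)c(Oc2cc(OC)cc(CCCCCCCCCCCCC=C)c2)c(OC)c1
F5 | step 6 | 1-ethenyl-3,5-dimethoxy-2-[3-methoxy-5-(tetradec-13-en-1-yl)phenoxy]benzene | COc1cc(C=C)c(Oc2cc(OC)cc(CCCCCCCCCCCCC=C)c2)c(OC)c1
F6 | step 6 | 20-membered macrocyclic styrenyl alkene, tri-O-methyl, ring B–CH=CH–(CH2)12–ring A (E/Z mixture) | COc1cc2cc(c1)Oc1c(OC)cc(OC)cc1C=CCCCCCCCCCCCC2
F7 | step 6 | tri-O-methyl ether of the target (ring A OMe, ring B b2-OMe and b4-OMe) | COc1cc2cc(c1)Oc1c(OC)cc(OC)cc1CCCCCCCCCCCCCC2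
F8 | step 8 | b1 phenylselenide of vinylogous ester 16 | COC1=CC(=O)C2([Se]c3ccccc3)Oc3cc(OC)cc(c3)CCCCCCCCCCCCCCC2C1
F0 | step 7 | none | none
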